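Ring A is cut at C4a–C5 and C8a–C8. The C5(Me)–C6(OMe)–C7(H)–C8(OH) edge comes from a 4-methyl-1,1,3-trioxygenated diene, and the C4a–C8a edge, with C1 and the C4 side chain attached, from an alkynoate. One Diels–Alder addition with aromatisation therefore makes the whole hexasubstituted resorcylate, with O-8 free beside the C1 ester. The dienophile is a benzyl hex-2-ynoate whose 4S methyl centre comes from a Marshall propargylation. It already carries the ring B ester on O-9 and a single silyl ether on O-3, so that no diol is ever exposed. Afterwards C3 is oxidised and hydrogenolysis lets the keto acid close to the lactol.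

Key step: step 12

Remark on the chemistry: C3 is a hemiketal carbon that equilibrates through the open keto acid, so its 3R configuration (hydroxyl axial and trans to the pseudoaxial C4 methyl, acyloxymethyl equatorial) is taken to be the thermodynamic one and only C4 (S) has to be set; atom numbers are those of the isochromanone, with C9 for the CH2 on C3.

Step 1
Reactants: 1 4,5-dimethylbenzene-1,3-diol
Product: 3 2,4-dihydroxy-5,6-dimethylbenzaldehyde, via aryl iminium chloride 2 (not isolated)
Conditions: POCl3, DMF, MeCN, 0 °C → rt; then H2O, 50 °C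
Reagents that add atoms: N,N-dimethylformamide CN(C)C=O; water O
Why: Vilsmeier–Haack formylation, in which the chloroiminium ion should attack C6 of the resorcinol, the only free position para to one hydroxyl and ortho to the other, and hydrolysis of iminium 2 releases the aldehyde.

Step 2
Reactants: 3 2,4-dihydroxy-5,6-dimethylbenzaldehyde
Product: 4 2,4-bis(benzyloxy)-5,6-dimethylbenzaldehyde
Conditions: BnBr (2.4 equiv), K2CO3, DMF, 60 °C
Reagents that add atoms: benzyl bromide BrCc1ccccc1
Why: Williamson ether synthesis on both phenoxides, the excess of bromide and gentle heating serving to alkylate also the hydrogen-bonded ortho hydroxyl.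

Step 3
Reactants: 4 2,4-bis(benzyloxy)-5,6-dimethylbenzaldehyde
Product: 5 2,4-bis(benzyloxy)-5,6-dimethylbenzoic acid
Conditions: NaClO2, NaH2PO4, 2-methylbut-2-ene, t-BuOH/H2O, rt
Reagents that add atoms: sodium chlorite [Na+].[O-]Cl=O
Why: Pinnick oxidation, in which chlorous acid converts the hindered aldehyde into the acid while the alkene traps hypochlorous acid and so protects the electron-rich ring from chlorination.

Step 4
Reactants: 6 (R)-but-3-yn-2-ol
Product: 7 (R)-but-3-yn-2-yl methanesulfonate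
Conditions: MsCl, Et3N, CH2Cl2, −78 → 0 °C
Reagents that add atoms: methanesulfonyl chloride CS(=O)(=O)Cl
Why: O-sulfonylation of the alcohol, which leaves the C–O bond untouched so that the R configuration is retained.

Step 5
Reactants: 7 (R)-but-3-yn-2-yl methanesulfonate; 8 (tert-butyldimethylsilyloxy)acetaldehyde
Product: 10 (2S,3S)-1-[(tert-butyldimethylsilyl)oxy]-3-methylpent-4-yn-2-ol, via (P)-buta-1,2-dienyl(ethyl)zinc 9 (not isolated)
Conditions: Pd(OAc)2 (5 mol%), PPh3 (5 mol%), Et2Zn (3 equiv), THF, −78 → −20 °C; aq. NH4Cl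
Reagents that add atoms: none
Why: Marshall propargylation, in which zerovalent palladium displaces the mesylate in an anti SN2′ sense, transmetalation gives allenylzinc 9, and this adds to aldehyde 8 through a cyclic SE2′ transition state on the face that bears the metal, so that the methyl-bearing carbon is formed with overall inversion (S) and the carbinol anti to it (S); the carbinol centre is later oxidised away, so only the methyl centre has to be clean.

Step 6
Reactants: 10 (2S,3S)-1-[(tert-butyldimethylsilyl)oxy]-3-methylpent-4-yn-2-ol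
Product: 11 (2S,3S)-1,2-bis[(tert-butyldimethylsilyl)oxy]-3-methylpent-4-yne
Conditions: TBSOTf, 2,6-lutidine, CH2Cl2, −78 → 0 °C
Reagents that add atoms: tert-butyldimethylsilyl trifluoromethanesulfonate CC(C)(C)[Si](C)(C)OS(=O)(=O)C(F)(F)F
Why: Silylation of a secondary alcohol with a silyl triflate and a hindered base, which is fast even next to the branched carbon and touches no stereocentre.

Step 7
Reactants: 11 (2S,3S)-1,2-bis[(tert-butyldimethylsilyl)oxy]-3-methylpent-4-yne
Product: 12 (2S,3S)-2-[(tert-butyldimethylsilyl)oxy]-3-methylpent-4-yn-1-ol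
Conditions: HF·pyridine, pyridine, THF, 0 °C → rt
Reagents that add atoms: none
Why: Selective silyl ether cleavage, since buffered fluoride attacks the unhindered primary silyl ether much faster than the secondary one beside the branched carbon, and the acidic medium excludes base-induced silyl migration.

Step 8
Reactants: 12 (2S,3S)-2-[(tert-butyldimethylsilyl)oxy]-3-methylpent-4-yn-1-ol; 5 2,4-bis(benzyloxy)-5,6-dimethylbenzoic acid
Product: 13 (2S,3S)-2-[(tert-butyldimethylsilyl)oxy]-3-methylpent-4-yn-1-yl 2,4-bis(benzyloxy)-5,6-dimethylbenzoate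
Conditions: PPh3, DIAD, THF, 0 °C → rt
Reagents that add atoms: none
Why: Mitsunobu esterification, in which the carboxylate of the di-ortho-substituted acid attacks the activated primary carbon, so that the crowding at the acyl carbon does not matter and no stereocentre is involved.

Step 9
Reactants: 13 (2S,3S)-2-[(tert-butyldimethylsilyl)oxy]-3-methylpent-4-yn-1-yl 2,4-bis(benzyloxy)-5,6-dimethylbenzoate; 14 benzyl chloroformate
Product: 16 benzyl (4S,5S)-6-{[2,4-bis(benzyloxy)-5,6-dimethylbenzoyl]oxy}-5-[(tert-butyldimethylsilyl)oxy]-4-methylhex-2-ynoate, via lithium acetylide 15 (not isolated)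
Conditions: n-BuLi (1.05 equiv), THF, −78 °C; then 14, −78 → −30 °C
Reagents that add atoms: none
Why: Acylation of a lithium acetylide with a chloroformate, relying on deprotonation of the terminal alkyne being far faster than attack of n-BuLi on the hindered benzoate, with the cold, base-poor quench leaving the propargylic C4–H alone.

Step 10
Reactants: 17 methyl 3-oxopentanoate
Product: 18 methyl (E)-3-methoxypent-2-enoate
Conditions: HC(OMe)3, H2SO4 (cat.), MeOH, rt → 50 °C; distillation
Reagents that add atoms: trimethyl orthoformate COC(OC)OC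
Why: Enol ether formation by acid-catalysed ketalisation of the ketone carbonyl of the β-keto ester and loss of methanol towards the conjugated E enoate.

Step 11
Reactants: 18 methyl (E)-3-methoxypent-2-enoate
Product: 20 (1Z,3Z)-1,3-dimethoxy-1-[(trimethylsilyl)oxy]penta-1,3-diene, via lithium dienolate 19 (not isolated)
Conditions: LiN(iPr)2, THF, −78 °C; then Me3SiCl, −78 → 0 °C
Reagents that add atoms: chlorotrimethylsilane C[Si](C)(C)Cl
Why: Kinetic γ-deprotonation of the β-alkoxy enoate to the extended dienolate followed by O-silylation (silyl ketene acetal formation); the geometry at C1 is of no consequence, and the 3Z isomer, whose methyl group points away from the diene interior, is the one able to reach the s-cis conformation.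

Step 12
Reactants: 16 benzyl (4S,5S)-6-{[2,4-bis(benzyloxy)-5,6-dimethylbenzoyl]oxy}-5-[(tert-butyldimethylsilyl)oxy]-4-methylhex-2-ynoate; 20 (1Z,3Z)-1,3-dimethoxy-1-[(trimethylsilyl)oxy]penta-1,3-diene
Product: 22 benzyl 6-[(2S,3S)-4-{[2,4-bis(benzyloxy)-5,6-dimethylbenzoyl]oxy}-3-[(tert-butyldimethylsilyl)oxy]butan-2-yl]-2-hydroxy-4-methoxy-5-methylbenzoate, via cyclohexa-1,4-diene cycloadduct 21 (not isolated)
Conditions: 20 (3 equiv), PhMe (2 M), 120 °C, sealed tube; then SiO2, CH2Cl2, rt
Reagents that add atoms: none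
Why: The electron-rich diene 20 and the ynoate 16 should combine in a thermal, asynchronous (4+2) cycloaddition in which the methyl-bearing terminus of the diene, remote from the ketene acetal and carrying the largest HOMO coefficient, bonds to the β-carbon of the ynoate (future C4a) and the ketene acetal carbon bonds to the α-carbon (future C8a); cycloadduct 21 then expels methoxytrimethylsilane from its ketal carbon and the ring CH and becomes aromatic. The closest known reaction type is the Diels–Alder benzannulation of 1,3-dialkoxy-1-silyloxybuta-1,3-dienes with acetylenic esters to 6-substituted 4-methoxysalicylates, applied here to a γ-branched ynoate and a 4-methylated diene. Ring A is closed by the intermolecular cycloaddition itself, both new bonds (C4a–C5 and C8a–C8) being formed suprafacially on each partner, so no separate ring-closing mode arises. No lasting stereocentre is created, because the two sp3 ring carbons of 21 are flattened on aromatisation, and the existing 4S centre is only propargylic in a base-free medium and should be retained. The step needs regioselectivity, secured by the matched polarisation of the partners (O-8 ends up ortho and the methoxyl para to the ester-bearing carbon), and chemoselectivity, given because the ynoate is the only electron-poor π bond while the hindered aryl ester, benzyl ethers and silyl ether are inert. The branched C4 substituent and the 4-methyl group of the diene will slow the addition, hence the excess of diene, high concentration and heat.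

Step 13
Reactants: 22 benzyl 6-[(2S,3S)-4-{[2,4-bis(benzyloxy)-5,6-dimethylbenzoyl]oxy}-3-[(tert-butyldimethylsilyl)oxy]butan-2-yl]-2-hydroxy-4-methoxy-5-methylbenzoate
Product: 23 benzyl 6-[(2S,3S)-4-{[2,4-bis(benzyloxy)-5,6-dimethylbenzoyl]oxy}-3-hydroxybutan-2-yl]-2-hydroxy-4-methoxy-5-methylbenzoate
Conditions: HF·pyridine, THF, 0 °C → rt
Reagents that add atoms: none
Why: Fluoride-mediated desilylation under weakly acidic conditions, chosen so that no alkoxide is formed and the freed C3 hydroxyl neither attacks the benzyl ester nor takes over the hindered ring B acyl group; the crude alcohol is to be oxidised at once.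

Step 14
Reactants: 23 benzyl 6-[(2S,3S)-4-{[2,4-bis(benzyloxy)-5,6-dimethylbenzoyl]oxy}-3-hydroxybutan-2-yl]-2-hydroxy-4-methoxy-5-methylbenzoate
Product: 24 benzyl 6-[(2S)-4-{[2,4-bis(benzyloxy)-5,6-dimethylbenzoyl]oxy}-3-oxobutan-2-yl]-2-hydroxy-4-methoxy-5-methylbenzoate
Conditions: Dess–Martin periodinane, NaHCO3, CH2Cl2, 0 °C → rt
Reagents that add atoms: none
Why: Dess–Martin oxidation of the secondary alcohol under buffered, near-neutral conditions, which tolerates the hydrogen-bonded phenol and should not enolise the new ketone towards C4, whose C–H is held in the plane of the doubly ortho-substituted ring.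

Step 15
Reactants: 24 benzyl 6-[(2S)-4-{[2,4-bis(benzyloxy)-5,6-dimethylbenzoyl]oxy}-3-oxobutan-2-yl]-2-hydroxy-4-methoxy-5-methylbenzoate
Product: 26 [(3R,4S)-3,8-dihydroxy-6-methoxy-4,5-dimethyl-1-oxo-3,4-dihydro-1H-isochromen-3-yl]methyl 2,4-dihydroxy-5,6-dimethylbenzoate, via open keto acid 25 (not isolated)
Conditions: H2 (1 atm), Pd/C (10 wt%), EtOAc, rt
Reagents that add atoms: none
Why: Hydrogenolysis of the benzyl ester and both benzyl ethers under neutral conditions, after which the acid of 25 adds to the C3 ketone (6-exo-trig lactolisation); C3 is set under thermodynamic control, with the C4 methyl pseudoaxial to avoid the C5 methyl, the C3 hydroxyl axial on the opposite face (anomeric effect) and the acyloxymethyl group equatorial, which is the 3R,4S arrangement.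

Compound list
1 | 4,5-dimethylbenzene-1,3-diol | Cc1cc(O)cc(O)c1C | starting material
2 | [(2,4-dihydroxy-5,6-dimethylphenyl)methylidene]dimethyliminium chloride | C[N+](C)=Cc1c(O)cc(O)c(C)c1C.[Cl-] | intermediate
3 | 2,4-dihydroxy-5,6-dimethylbenzaldehyde | O=Cc1c(O)cc(O)c(C)c1C | intermediate
4 | 2,4-bis(benzyloxy)-5,6-dimethylbenzaldehyde | O=Cc1c(OCc2ccccc2)cc(OCc2ccccc2)c(C)c1C | intermediate
5 | 2,4-bis(benzyloxy)-5,6-dimethylbenzoic acid | OC(=O)c1c(OCc2ccccc2)cc(OCc2ccccc2)c(C)c1C | intermediate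
6 | (R)-but-3-yn-2-ol | C#C[C@@H](C)O | starting material
7 | (R)-but-3-yn-2-yl methanesulfonate | C#C[C@@H](C)OS(C)(=O)=O | intermediate
8 | (tert-butyldimethylsilyloxy)acetaldehyde | O=CCO[Si](C)(C)C(C)(C)C | starting material
9 | (P)-buta-1,2-dienyl(ethyl)zinc | CC[Zn]C([H])=[C@]=C(C)[H] | intermediate
10 | (2S,3S)-1-[(tert-butyldimethylsilyl)oxy]-3-methylpent-4-yn-2-ol (anti) | C#C[C@H](C)[C@H](O)CO[Si](C)(C)C(C)(C)C | intermediate
11 | (2S,3S)-1,2-bis[(tert-butyldimethylsilyl)oxy]-3-methylpent-4-yne | C#C[C@H](C)[C@H](O[Si](C)(C)C(C)(C)C)CO[Si](C)(C)C(C)(C)C | intermediate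
12 | (2S,3S)-2-[(tert-butyldimethylsilyl)oxy]-3-methylpent-4-yn-1-ol | C#C[C@H](C)[C@H](O[Si](C)(C)C(C)(C)C)CO | intermediate
13 | (2S,3S)-2-[(tert-butyldimethylsilyl)oxy]-3-methylpent-4-yn-1-yl 2,4-bis(benzyloxy)-5,6-dimethylbenzoate | C#C[C@H](C)[C@H](O[Si](C)(C)C(C)(C)C)COC(=O)c1c(OCc2ccccc2)cc(OCc2ccccc2)c(C)c1C | intermediate
14 | benzyl chloroformate | O=C(Cl)OCc1ccccc1 | starting material
15 | lithium acetylide of 13 | [Li]C#C[C@H](C)[C@H](O[Si](C)(C)C(C)(C)C)COC(=O)c1c(OCc2ccccc2)cc(OCc2ccccc2)c(C)c1C | intermediate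
16 | benzyl (4S,5S)-6-{[2,4-bis(benzyloxy)-5,6-dimethylbenzoyl]oxy}-5-[(tert-butyldimethylsilyl)oxy]-4-methylhex-2-ynoate | O=C(OCc1ccccc1)C#C[C@H](C)[C@H](O[Si](C)(C)C(C)(C)C)COC(=O)c1c(OCc2ccccc2)cc(OCc2ccccc2)c(C)c1C | intermediate
17 | methyl 3-oxopentanoate | CCC(=O)CC(=O)OC | starting material
18 | methyl (E)-3-methoxypent-2-enoate | CC/C(OC)=C\C(=O)OC | intermediate
19 | lithium (1E,3Z)-1,3-dimethoxypenta-1,3-dien-1-olate | C/C=C(OC)/C=C(/OC)O[Li] | intermediate
20 | (1Z,3Z)-1,3-dimethoxy-1-[(trimethylsilyl)oxy]penta-1,3-diene | C/C=C(OC)/C=C(/OC)O[Si](C)(C)C | intermediate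
21 | benzyl 2-[(2S,3S)-4-{[2,4-bis(benzyloxy)-5,6-dimethylbenzoyl]oxy}-3-[(tert-butyldimethylsilyl)oxy]butan-2-yl]-4,6-dimethoxy-3-methyl-6-[(trimethylsilyl)oxy]cyclohexa-1,4-diene-1-carboxylate (ring centres C3 and C6 undefined) | COC1=CC(OC)(O[Si](C)(C)C)C(C(=O)OCc2ccccc2)=C([C@H](C)[C@H](O[Si](C)(C)C(C)(C)C)COC(=O)c2c(OCc3ccccc3)cc(OCc3ccccc3)c(C)c2C)C1C | intermediate
22 | benzyl 6-[(2S,3S)-4-{[2,4-bis(benzyloxy)-5,6-dimethylbenzoyl]oxy}-3-[(tert-butyldimethylsilyl)oxy]butan-2-yl]-2-hydroxy-4-methoxy-5-methylbenzoate | COc1cc(O)c(C(=O)OCc2ccccc2)c(c1C)[C@H](C)[C@H](O[Si](C)(C)C(C)(C)C)COC(=O)c1c(OCc2ccccc2)cc(OCc2ccccc2)c(C)c1C | intermediate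
23 | benzyl 6-[(2S,3S)-4-{[2,4-bis(benzyloxy)-5,6-dimethylbenzoyl]oxy}-3-hydroxybutan-2-yl]-2-hydroxy-4-methoxy-5-methylbenzoate | COc1cc(O)c(C(=O)OCc2ccccc2)c(c1C)[C@H](C)[C@H](O)COC(=O)c1c(OCc2ccccc2)cc(OCc2ccccc2)c(C)c1C | intermediate
24 | benzyl 6-[(2S)-4-{[2,4-bis(benzyloxy)-5,6-dimethylbenzoyl]oxy}-3-oxobutan-2-yl]-2-hydroxy-4-methoxy-5-methylbenzoate | COc1cc(O)c(C(=O)OCc2ccccc2)c(c1C)[C@H](C)C(=O)COC(=O)c1c(OCc2ccccc2)cc(OCc2ccccc2)c(C)c1C | intermediate
25 | 6-[(2S)-4-[(2,4-dihydroxy-5,6-dimethylbenzoyl)oxy]-3-oxobutan-2-yl]-2-hydroxy-4-methoxy-5-methylbenzoic acid | COc1cc(O)c(C(=O)O)c(c1C)[C@H](C)C(=O)COC(=O)c1c(O)cc(O)c(C)c1C | intermediate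
26 | [(3R,4S)-3,8-dihydroxy-6-methoxy-4,5-dimethyl-1-oxo-3,4-dihydro-1H-isochromen-3-yl]methyl 2,4-dihydroxy-5,6-dimethylbenzoate | COc1cc(O)c2c(c1C)[C@H](C)[C@](O)(COC(=O)c1c(O)cc(O)c(C)c1C)OC2=O | target

Total step count: 15 (ring B acid, steps 1–3; alkynoate, steps 4–9; diene, steps 10–11; key step 12; endgame, steps 13–15).
Longest linear sequence: 10 steps, from 6 through steps 4–9 and 12–15.

Steps most likely to fail

Step 12. Both reacting termini are hindered (the γ-branched ynoate and the 4-methyl end of the diene), so the cycloaddition may be slower than desilylation, hydrogen shift or oligomerisation of the diene. The fallback raises the reactivity of the dienophile by changing its activating group. It sets out from 13: the lithium acetylide 15 is formylated (n-BuLi, THF, −78 °C; DMF; quench into aq. KH2PO4) to the ynal (2S,3S)-2-[(tert-butyldimethylsilyl)oxy]-3-methyl-6-oxohex-4-yn-1-yl 2,4-bis(benzyloxy)-5,6-dimethylbenzoate F1. This far more electron-poor alkyne should add diene 20 at or near room temperature to give the formyl analogue of cycloadduct 21, F2, which should aromatise with loss of methoxytrimethylsilane to (2S,3S)-2-[(tert-butyldimethylsilyl)oxy]-3-(2-formyl-3-hydroxy-5-methoxy-6-methylphenyl)butyl 2,4-bis(benzyloxy)-5,6-dimethylbenzoate F3. Pinnick oxidation (NaClO2, NaH2PO4, 2-methylbut-2-ene) would give 6-[(2S,3S)-4-{[2,4-bis(benzyloxy)-5,6-dimethylbenzoyl]oxy}-3-[(tert-butyldimethylsilyl)oxy]butan-2-yl]-2-hydroxy-4-methoxy-5-methylbenzoic acid F4, and alkylation of its carboxylate (BnBr, KHCO3, DMF) comes back to the route at 22.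

Step 13. Once the C3 hydroxyl is free it may close onto the hydrogen-bonded, activated benzyl salicylate (δ-lactonisation) or take over the acyl group from O-9, and the hindered silyl ether may need conditions forcing enough for this to happen. The fallback deactivates the ester before the hydroxyl is released. It sets out from 22: O-benzylation of the C8 phenol (BnBr, K2CO3, DMF) gives benzyl 2-(benzyloxy)-6-[(2S,3S)-4-{[2,4-bis(benzyloxy)-5,6-dimethylbenzoyl]oxy}-3-[(tert-butyldimethylsilyl)oxy]butan-2-yl]-4-methoxy-5-methylbenzoate F5, whose doubly ortho-substituted benzoate, no longer hydrogen-bonded, is a poor acyl donor. Desilylation (HF·pyridine, THF) would then give benzyl 2-(benzyloxy)-6-[(2S,3S)-4-{[2,4-bis(benzyloxy)-5,6-dimethylbenzoyl]oxy}-3-hydroxybutan-2-yl]-4-methoxy-5-methylbenzoate F6, and Dess–Martin oxidation benzyl 2-(benzyloxy)-6-[(2S)-4-{[2,4-bis(benzyloxy)-5,6-dimethylbenzoyl]oxy}-3-oxobutan-2-yl]-4-methoxy-5-methylbenzoate F7. Hydrogenolysis of all four benzyl groups (H2, Pd/C) comes back to the route at keto acid 25, which closes to 26.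

Step 5. The allenylzinc intermediate may racemise before it adds, or the hydrate-prone α-silyloxy aldehyde may convert poorly, so that the only lasting stereocentre is set with insufficient purity. The fallback sets the same methyl/carbinol pair by crotylboration and makes the alkyne afterwards. It sets out from 8: Brown crotylboration with the (E)-crotyldiisopinocampheylborane enantiomer that attacks the Si face of the aldehyde (expected to be the one made from (+)-α-pinene; THF, −78 °C; then NaOH, H2O2) should give (2S,3S)-1-[(tert-butyldimethylsilyl)oxy]-3-methylpent-4-en-2-ol F8. Silylation (TBSOTf, 2,6-lutidine) gives (2S,3S)-1,2-bis[(tert-butyldimethylsilyl)oxy]-3-methylpent-4-ene F9, and ozonolysis (O3, CH2Cl2, −78 °C; PPh3) gives (2R,3S)-3,4-bis[(tert-butyldimethylsilyl)oxy]-2-methylbutanal F10. Ohira–Bestmann homologation (dimethyl (1-diazo-2-oxopropyl)phosphonate, K2CO3, MeOH, 0 °C) comes back to the route at 11.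

Further compounds
F1 | step 12 | (2S,3S)-2-[(tert-butyldimethylsilyl)oxy]-3-methyl-6-oxohex-4-yn-1-yl 2,4-bis(benzyloxy)-5,6-dimethylbenzoate | O=CC#C[C@H](C)[C@H](O[Si](C)(C)C(C)(C)C)COC(=O)c1c(OCc2ccccc2)cc(OCc2ccccc2)c(C)c1C
F2 | step 12 | formyl analogue of cycloadduct 21 (CHO in place of the benzyl ester; not isolated) | COC1=CC(OC)(O[Si](C)(C)C)C(C=O)=C([C@H](C)[C@H](O[Si](C)(C)C(C)(C)C)COC(=O)c2c(OCc3ccccc3)cc(OCc3ccccc3)c(C)c2C)C1C
F3 | step 12 | (2S,3S)-2-[(tert-butyldimethylsilyl)oxy]-3-(2-formyl-3-hydroxy-5-methoxy-6-methylphenyl)butyl 2,4-bis(benzyloxy)-5,6-dimethylbenzoate | COc1cc(O)c(C=O)c(c1C)[C@H](C)[C@H](O[Si](C)(C)C(C)(C)C)COC(=O)c1c(OCc2ccccc2)cc(OCc2ccccc2)c(C)c1C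
F4 | step 12 | 6-[(2S,3S)-4-{[2,4-bis(benzyloxy)-5,6-dimethylbenzoyl]oxy}-3-[(tert-butyldimethylsilyl)oxy]butan-2-yl]-2-hydroxy-4-methoxy-5-methylbenzoic acid | COc1cc(O)c(C(=O)O)c(c1C)[C@H](C)[C@H](O[Si](C)(C)C(C)(C)C)COC(=O)c1c(OCc2ccccc2)cc(OCc2ccccc2)c(C)c1C
F5 | step 13 | benzyl 2-(benzyloxy)-6-[(2S,3S)-4-{[2,4-bis(benzyloxy)-5,6-dimethylbenzoyl]oxy}-3-[(tert-butyldimethylsilyl)oxy]butan-2-yl]-4-methoxy-5-methylbenzoate | COc1cc(OCc2ccccc2)c(C(=O)OCc2ccccc2)c(c1C)[C@H](C)[C@H](O[Si](C)(C)C(C)(C)C)COC(=O)c1c(OCc2ccccc2)cc(OCc2ccccc2)c(C)c1C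
F6 | step 13 | benzyl 2-(benzyloxy)-6-[(2S,3S)-4-{[2,4-bis(benzyloxy)-5,6-dimethylbenzoyl]oxy}-3-hydroxybutan-2-yl]-4-methoxy-5-methylbenzoate | COc1cc(OCc2ccccc2)c(C(=O)OCc2ccccc2)c(c1C)[C@H](C)[C@H](O)COC(=O)c1c(OCc2ccccc2)cc(OCc2ccccc2)c(C)c1C
F7 | step 13 | benzyl 2-(benzyloxy)-6-[(2S)-4-{[2,4-bis(benzyloxy)-5,6-dimethylbenzoyl]oxy}-3-oxobutan-2-yl]-4-methoxy-5-methylbenzoate | COc1cc(OCc2ccccc2)c(C(=O)OCc2ccccc2)c(c1C)[C@H](C)C(=O)COC(=O)c1c(OCc2ccccc2)cc(OCc2ccccc2)c(C)c1C
F8 | step 5 | (2S,3S)-1-[(tert-butyldimethylsilyl)oxy]-3-methylpent-4-en-2-ol | C=C[C@H](C)[C@H](O)CO[Si](C)(C)C(C)(C)C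
F9 | step 5 | (2S,3S)-1,2-bis[(tert-butyldimethylsilyl)oxy]-3-methylpent-4-ene | C=C[C@H](C)[C@H](O[Si](C)(C)C(C)(C)C)CO[Si](C)(C)C(C)(C)C
F10 | step 5 | (2R,3S)-3,4-bis[(tert-butyldimethylsilyl)oxy]-2-methylbutanal | O=C[C@H](C)[C@H](O[Si](C)(C)C(C)(C)C)CO[Si](C)(C)C(C)(C)C
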